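**Plan**

- Retrosynthesis: cut C12–C13 (B-alkyl Suzuki to a ready-made bromobutenolide), C9–C11 (Stille on a C8=C9 enol triflate) and C8–C17 (enolate methylation); then take C3 and C18 out of ring A together, which contracts it to a cyclopentenone β-keto ester; this is cut at C4=C5 (Knoevenagel), C2–C4 (Roskamp) and C1–C10 (allylation) back to 2-methylcyclohexane-1,3-dione.
- Enabling feature: ring A (C1–C5, C10) has its only ring oxygen on C2 and the carboxyl-level carbon C19 on C4, 1,3 to each other across the unsubstituted methylene C3. This γ-oxo ester array is the retron of a one-carbon homologation of a cyclic β-keto ester. C4 also carries the methyl C18, which a second methylene unit can supply.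
- Forward order of rings: ring B comes from the dione; a five-membered ring (C10, C1, C2, C4, C5) is annulated onto C5–C10; one operation with a zinc carbenoid inserts C3 between C2 and C4 (ring A becomes six-membered), puts C18 on C4 and leaves a C5=C6 alkene; the butenolide is attached last as an intact ring.
- Stereochemistry: C10 from enzymatic desymmetrisation of the prochiral dione; C4 from α-face attack on a dienolate, anti to the C10 methyl; C2 from a thermodynamic (dissolving-metal) ketone reduction to the equatorial alcohol; C5 and C6 together from α-face hydroboration of the C5=C6 alkene.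
- The C2 ketone and C19 ester are reduced in one step, and the three hydroxyls are carried as TBS ethers through the side-chain construction.

Key step: step 8

Remark: bicyclic compounds are described with labdane locants (ring A C1–C5/C10, ring B C5–C10, C17 on C8, C18 α and C19 β on C4, C20 β on C10, butenolide C13–C16); α/β refer to the usual drawing with the C10 methyl β.
Remark: the yeast reduction of 3 is taken to give the (2S,3S)-ketol; its reduced carbon becomes C5 and its surviving ketone C9, which corresponds to 10S in the target.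

**Route**

Step 1
Reactants: 1 2-methylcyclohexane-1,3-dione; 2 allyl bromide
Product: 3 2-allyl-2-methylcyclohexane-1,3-dione
Conditions: 1 M NaOH (aq), rt
Reagents that add atoms: none
Why: C-alkylation of the dione enolate with an allylic halide (enolate allylation) should give the prochiral 2,2-disubstituted dione; no stereocentre is formed.

Step 2
Reactants: 3 2-allyl-2-methylcyclohexane-1,3-dione
Product: 4 (2S,3S)-2-allyl-3-hydroxy-2-methylcyclohexan-1-one
Conditions: baker's yeast, sucrose, H2O, 30 °C
Reagents that add atoms: none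
Why: Enzymatic desymmetrising reduction of one of two enantiotopic ketones (yeast reduction of a 2,2-disubstituted cyclohexane-1,3-dione) should give the (2S,3S)-ketol, so the quaternary carbon (future C10) is set by the enzyme's choice of carbonyl group.

Step 3
Reactants: 4 (2S,3S)-2-allyl-3-hydroxy-2-methylcyclohexan-1-one
Product: 5 (6S,7S)-6-allyl-6-methyl-1,4-dioxaspiro[4.5]decan-7-ol
Conditions: ethylene glycol, PPTS (cat.), benzene, reflux (Dean–Stark)
Reagents that add atoms: ethylene glycol, OCCO
Why: Acid-catalysed ketalisation (dioxolane formation) masks the remaining ketone (future C9), so the two oxygenated ring carbons stay differentiated.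

Step 4
Reactants: 5 (6S,7S)-6-allyl-6-methyl-1,4-dioxaspiro[4.5]decan-7-ol
Product: 6 (6S)-6-allyl-6-methyl-1,4-dioxaspiro[4.5]decan-7-one
Conditions: Dess–Martin periodinane, pyridine, CH2Cl2, rt
Reagents that add atoms: none
Why: Dess–Martin oxidation of the secondary alcohol should give the ketone that becomes C5; the carbinol centre is erased and the quaternary centre is untouched.

Step 5
Reactants: 6 (6S)-6-allyl-6-methyl-1,4-dioxaspiro[4.5]decan-7-one
Product: 8 2-[(6S)-6-methyl-7-oxo-1,4-dioxaspiro[4.5]decan-6-yl]acetaldehyde, via ozonide 7 (not isolated)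
Conditions: O3, CH2Cl2, -78 °C; then PPh3, -78 °C to rt
Reagents that add atoms: ozone, [O-][O+]=O
Why: Ozonolysis with reductive work-up should cleave the terminal alkene to the aldehyde (C2) without affecting the ketone or the ketal.

Step 6
Reactants: 8 2-[(6S)-6-methyl-7-oxo-1,4-dioxaspiro[4.5]decan-6-yl]acetaldehyde; 9 ethyl diazoacetate
Product: 10 ethyl 4-[(6S)-6-methyl-7-oxo-1,4-dioxaspiro[4.5]decan-6-yl]-3-oxobutanoate
Conditions: SnCl2 (10 mol %), CH2Cl2, rt
Reagents that add atoms: none
Why: Roskamp homologation (Lewis-acid-catalysed reaction of a diazo ester with an aldehyde) should convert the aldehyde, far more reactive than the hindered ketone, into the β-keto ester that holds C2, C4 and C19.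

Step 7
Reactants: 10 ethyl 4-[(6S)-6-methyl-7-oxo-1,4-dioxaspiro[4.5]decan-6-yl]-3-oxobutanoate
Product: 11 ethyl (7aS)-7,7-(ethylenedioxy)-7a-methyl-2-oxo-2,4,5,6,7,7a-hexahydro-1H-indene-3-carboxylate
Conditions: piperidine (0.2 equiv), AcOH (0.2 equiv), benzene, reflux (Dean–Stark)
Reagents that add atoms: none
Why: Intramolecular Knoevenagel condensation of the active methylene C4 onto the ring ketone C5 (5-exo-trig aldol addition, then loss of water) should close the cyclopentenone of this 1,4-dicarbonyl array.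

Step 8
Reactants: 11 ethyl (7aS)-7,7-(ethylenedioxy)-7a-methyl-2-oxo-2,4,5,6,7,7a-hexahydro-1H-indene-3-carboxylate
Product: 14 ethyl 9,9-(ethylenedioxy)-4α,10β-dimethyl-2-oxo-Δ5-octalin-4β-carboxylate, via zinc dienolate 12 (not isolated), via zinc homoenolate 13 (not isolated)
Conditions: Et2Zn (6 equiv), CH2I2 (6 equiv), CH2Cl2, 0 °C; add 11, 0 °C to rt; TMSCl (0.2 equiv), rt; then sat. aq. NH4Cl
Reagents that add atoms: diiodomethane, ICI
Why: Proposed new method: the zinc dienolate of 11 (deprotonation at C6) should be C-methylenated at C4 by the carbenoid, and the resulting C4–CH2–Zn homoenolate should add to the C2 carbonyl (3-exo-trig) to give a bicyclo[2.1.0]pentan-1-olate whose shared C2–C4 bond, flanked by the oxygen donor and the ester acceptor, cleaves to the ring-expanded zinc dienolate 12; the closest known reaction type is the zinc-carbenoid chain extension of β-keto esters to γ-keto esters, here asked to act on a vinylogous (alkylidene) cyclic β-keto ester. With excess carbenoid and catalytic TMSCl, 12 should be methylenated a second time at its α-carbon C4 (tandem chain extension–homoenolate formation, known to give α-methyl γ-keto esters in acyclic cases but not yet to create a quaternary centre), and protonolysis of the C–Zn bond of 13 leaves the C18 methyl. Ring A thus arises by one-carbon expansion of the cyclopentenone, C3 being inserted between C2 and C4 through a cyclopropane that is closed 3-exo-trig and then opened; no other ring is closed. The one new stereocentre, C4, is set in the second methylenation by approach of the carbenoid to the α-face of the planar dienolate, anti to the axial C10 methyl that sits 1,3 to C4, which places C18 α and the ester (C19) β. The step needs attack at C4 and not at C6 in both dienolates, which chelation of zinc between the C2 and ester oxygens should secure by delivering the carbenoid to C4, and it needs the C4=C5 bond of 11 and the C5=C6 bond of 14 to resist Simmons–Smith cyclopropanation, which their conjugation to two carbonyls and their flanking quaternary centres should ensure.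

Step 9
Reactants: 14 ethyl 9,9-(ethylenedioxy)-4α,10β-dimethyl-2-oxo-Δ5-octalin-4β-carboxylate
Product: 15 9,9-(ethylenedioxy)-4β-(hydroxymethyl)-4α,10β-dimethyl-Δ5-octalin-2α-ol
Conditions: Li (excess), NH3(l)/THF, EtOH, -78 to -33 °C; then NH4Cl
Reagents that add atoms: none
Why: Dissolving-metal reduction should turn the C2 ketone into the thermodynamically preferred equatorial 2α-alcohol (an axial 2β-oxygen would be 1,3-diaxial to both the C10 methyl and C19) and, as a Bouveault–Blanc-type reduction, the C19 ester into the primary alcohol, while the isolated C5=C6 bond and the dioxolane are inert.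

Step 10
Reactants: 15 9,9-(ethylenedioxy)-4β-(hydroxymethyl)-4α,10β-dimethyl-Δ5-octalin-2α-ol
Product: 17 9,9-(ethylenedioxy)-4β-(hydroxymethyl)-4α,10β-dimethyl-5α-decalin-2α,6α-diol, via C6-alkylborane 16 (not isolated)
Conditions: BH3·THF (5 equiv), THF, 0 °C to rt; then 3 M NaOH, 30% H2O2, 0 °C to rt
Reagents that add atoms: hydrogen peroxide, OO
Why: Hydroboration–oxidation of the trisubstituted C5=C6 alkene is a syn, anti-Markovnikov addition that should occur on the α-face, opposite the axial C10 methyl and the axial C19 group, setting 5α-H (trans ring fusion) and 6α-OH together as in Δ5-steroids.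

Step 11
Reactants: 17 9,9-(ethylenedioxy)-4β-(hydroxymethyl)-4α,10β-dimethyl-5α-decalin-2α,6α-diol
Product: 18 2α,6α-dihydroxy-4β-(hydroxymethyl)-4α,10β-dimethyl-5α-decalin-9-one
Conditions: 1 M HCl (aq), THF, rt
Reagents that add atoms: water, O
Why: Acid hydrolysis of the dioxolane (acetal deprotection) should free the C9 ketone; the triol has no acid-labile neighbour and no enolisable stereocentre next to the ketone.

Step 12
Reactants: 18 2α,6α-dihydroxy-4β-(hydroxymethyl)-4α,10β-dimethyl-5α-decalin-9-one
Product: 19 2α,6α-bis(tert-butyldimethylsilyloxy)-4β-(tert-butyldimethylsilyloxymethyl)-4α,10β-dimethyl-5α-decalin-9-one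
Conditions: TBSOTf (3.6 equiv), 2,6-lutidine, CH2Cl2, -78 to 0 °C
Reagents that add atoms: tert-butyldimethylsilyl triflate, CC(C)(C)[Si](C)(C)OS(=O)(=O)C(F)(F)F
Why: Silyl ether formation with the silyl triflate should protect all three hydroxyls, including the hindered 6α-OH, while the weak base does not enolise the ketone.

Step 13
Reactants: 19 2α,6α-bis(tert-butyldimethylsilyloxy)-4β-(tert-butyldimethylsilyloxymethyl)-4α,10β-dimethyl-5α-decalin-9-one
Product: 20 8-methyl derivative of 19 (C8 epimers)
Conditions: LDA, THF, -78 °C; then MeI, -78 to 0 °C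
Reagents that add atoms: iodomethane, CI
Why: Enolate alkylation can occur only at C8 because the other α-carbon (C10) is quaternary; the new C8 centre need not be controlled, since C8 becomes sp2 in the next step.

Step 14
Reactants: 20 8-methyl derivative of 19 (C8 epimers)
Product: 21 C8=C9 enol triflate: 2α,6α-bis(TBSO)-19-(TBSO)-4α,8,10β-trimethyl-5α-octal-8-en-9-yl triflate
Conditions: KHMDS, THF, -78 °C; then PhNTf2, -78 to 0 °C
Reagents that add atoms: N-phenylbis(trifluoromethanesulfonimide), O=S(=O)(N(c1ccccc1)S(=O)(=O)C(F)(F)F)C(F)(F)F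
Why: O-triflation of the only possible enolate (towards C8) should give the tetrasubstituted C8=C9 enol triflate, as for other 2,2,6-trisubstituted cyclohexanones.

Step 15
Reactants: 21 C8=C9 enol triflate; 22 tributyl(vinyl)stannane
Product: 23 9-vinyl diene: 2α,6α-bis(TBSO)-19-(TBSO)-4α,8,10β-trimethyl-9-vinyl-5α-octal-8-ene
Conditions: Pd(PPh3)4 (5 mol %), LiCl (3 equiv), THF, reflux
Reagents that add atoms: none
Why: Stille coupling of a hindered cyclohexenyl triflate with a vinylstannane (known for 2,6,6-trisubstituted cyclohexenyl triflates) should install C11–C12 with the C8=C9 bond fixed in place.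

Step 16
Reactants: 23 9-vinyl diene; 24 4-bromofuran-2(5H)-one
Product: 26 2,6,19-tris-O-TBS ether of the target, via B-alkyl-9-BBN adduct 25 (not isolated)
Conditions: 9-BBN, THF, 0 °C to rt; then 24, PdCl2(dppf) (5 mol %), AsPh3, K3PO4 (aq), DMF, rt
Reagents that add atoms: none
Why: 9-BBN should hydroborate only the terminal vinyl carbon (the tetrasubstituted alkene is inert), and the primary alkylborane should undergo B-alkyl Suzuki–Miyaura coupling with the β-bromobutenolide to form C12–C13.

Step 17
Reactants: 26 2,6,19-tris-O-TBS ether of the target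
Product: 27 target, (2R,4S,5R,6S,10S)-2α,6α,19-trihydroxylabda-8,13-dien-15,16-olide (CNP0387838.1)
Conditions: HF·pyridine, THF/pyridine, 0 °C to rt
Reagents that add atoms: none
Why: Fluoride-mediated desilylation under buffered acidic conditions should remove the three TBS ethers without touching the base-sensitive butenolide, the tetrasubstituted alkene or any stereocentre.

**Compound list**

1 | 2-methylcyclohexane-1,3-dione | CC1C(=O)CCCC1=O | starting material
2 | allyl bromide | C=CCBr | starting material
3 | 2-allyl-2-methylcyclohexane-1,3-dione | C=CCC1(C)C(=O)CCCC1=O | intermediate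
4 | (2S,3S)-2-allyl-3-hydroxy-2-methylcyclohexan-1-one | C=CC[C@]1(C)C(=O)CCC[C@@H]1O | intermediate
5 | (6S,7S)-6-allyl-6-methyl-1,4-dioxaspiro[4.5]decan-7-ol | C=CC[C@]1(C)C2(OCCO2)CCC[C@@H]1O | intermediate
6 | (6S)-6-allyl-6-methyl-1,4-dioxaspiro[4.5]decan-7-one | C=CC[C@]1(C)C2(OCCO2)CCCC1=O | intermediate
7 | ozonide (1,2,4-trioxolane) of 6, formed in the flask | C1OC(OO1)C[C@]2(C)C3(OCCO3)CCCC2=O | intermediate
8 | 2-[(6S)-6-methyl-7-oxo-1,4-dioxaspiro[4.5]decan-6-yl]acetaldehyde | O=CC[C@]1(C)C2(OCCO2)CCCC1=O | intermediate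
9 | ethyl diazoacetate | CCOC(=O)C=[N+]=[N-] | starting material
10 | ethyl 4-[(6S)-6-methyl-7-oxo-1,4-dioxaspiro[4.5]decan-6-yl]-3-oxobutanoate | CCOC(=O)CC(=O)C[C@]1(C)C2(OCCO2)CCCC1=O | intermediate
11 | ethyl (7aS)-7,7-(ethylenedioxy)-7a-methyl-2-oxo-2,4,5,6,7,7a-hexahydro-1H-indene-3-carboxylate (C4=C5 cyclopentenone ester) | CCOC(=O)C1=C2CCCC3(OCCO3)[C@@]2(C)CC1=O | intermediate
12 | iodozinc dienolate of the ring-expanded 2-oxo Δ5 ester (C3 inserted), formed in the flask | CCOC(O[Zn]I)=C1CC(=O)C[C@@]2(C)C1=CCCC23OCCO3 | intermediate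
13 | 4α-(iodozinciomethyl) homoenolate of the ring-expanded keto ester, formed in the flask | CCOC(=O)[C@@]1(C[Zn]I)CC(=O)C[C@@]2(C)C1=CCCC23OCCO3 | intermediate
14 | ethyl 9,9-(ethylenedioxy)-4α,10β-dimethyl-2-oxo-Δ5-octalin-4β-carboxylate | CCOC(=O)[C@@]1(C)CC(=O)C[C@@]2(C)C1=CCCC23OCCO3 | intermediate
15 | 9,9-(ethylenedioxy)-4β-(hydroxymethyl)-4α,10β-dimethyl-Δ5-octalin-2α-ol | OC[C@@]1(C)C[C@H](O)C[C@@]2(C)C1=CCCC23OCCO3 | intermediate
16 | 6α-boryl-5α-H adduct of 15, formed in the flask (hydroxyls drawn free; present as borates) | OC[C@@]1(C)C[C@H](O)C[C@@]2(C)[C@H]1[C@@H](B)CCC23OCCO3 | intermediate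
17 | 9,9-(ethylenedioxy)-4β-(hydroxymethyl)-4α,10β-dimethyl-5α-decalin-2α,6α-diol | OC[C@@]1(C)C[C@H](O)C[C@@]2(C)[C@H]1[C@@H](O)CCC23OCCO3 | intermediate
18 | 2α,6α-dihydroxy-4β-(hydroxymethyl)-4α,10β-dimethyl-5α-decalin-9-one | OC[C@@]1(C)C[C@H](O)C[C@@]2(C)[C@H]1[C@@H](O)CCC2=O | intermediate
19 | 2,6,19-tris-O-TBS ether of 18 | CC(C)(C)[Si](C)(C)OC[C@@]1(C)C[C@H](O[Si](C)(C)C(C)(C)C)C[C@@]2(C)[C@H]1[C@@H](O[Si](C)(C)C(C)(C)C)CCC2=O | intermediate
20 | 8-methyl derivative of 19 (C8 epimers) | CC(C)(C)[Si](C)(C)OC[C@@]1(C)C[C@H](O[Si](C)(C)C(C)(C)C)C[C@@]2(C)[C@H]1[C@@H](O[Si](C)(C)C(C)(C)C)CC(C)C2=O | intermediate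
21 | C8=C9 enol triflate of 20 | CC(C)(C)[Si](C)(C)OC[C@@]1(C)C[C@H](O[Si](C)(C)C(C)(C)C)C[C@@]2(C)[C@H]1[C@@H](O[Si](C)(C)C(C)(C)C)CC(C)=C2OS(=O)(=O)C(F)(F)F | intermediate
22 | tributyl(vinyl)stannane | C=C[Sn](CCCC)(CCCC)CCCC | starting material
23 | 9-vinyl C8=C9 diene (tris-TBS) | CC(C)(C)[Si](C)(C)OC[C@@]1(C)C[C@H](O[Si](C)(C)C(C)(C)C)C[C@@]2(C)[C@H]1[C@@H](O[Si](C)(C)C(C)(C)C)CC(C)=C2C=C | intermediate
24 | 4-bromofuran-2(5H)-one | O=C1C=C(Br)CO1 | starting material
25 | C12 B-alkyl-9-BBN adduct of 23, formed in the flask | CC(C)(C)[Si](C)(C)OC[C@@]1(C)C[C@H](O[Si](C)(C)C(C)(C)C)C[C@@]2(C)[C@H]1[C@@H](O[Si](C)(C)C(C)(C)C)CC(C)=C2CCB3C4CCCC3CCC4 | intermediate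
26 | 2,6,19-tris-O-TBS ether of the target | CC(C)(C)[Si](C)(C)OC[C@@]1(C)C[C@H](O[Si](C)(C)C(C)(C)C)C[C@@]2(C)[C@H]1[C@@H](O[Si](C)(C)C(C)(C)C)CC(C)=C2CCC3=CC(=O)OC3 | intermediate
27 | (2R,4S,5R,6S,10S)-2α,6α,19-trihydroxylabda-8,13-dien-15,16-olide (CNP0387838.1) | CC1=C(CCC2=CC(=O)OC2)[C@@]2(C)C[C@@H](O)C[C@](C)(CO)[C@@H]2[C@@H](O)C1 | target

**Totals**

Total step count: 17. Longest linear sequence: 17 steps (1 to 27); the other starting materials (2, 9, 22, 24) are commercial.

**Steps most likely to fail**

Step 8 (bears the label). The second methylenation may not take place at the hindered, tetrasubstituted zinc dienolate, so that only protonation occurs at work-up; the carbenoid may also attack C6 instead of C4, or cyclopropanate the C5=C6 bond. The fallback sets out from 11, returns at 18 and uses known chemistry only. The ring expansion is stopped after one methylene insertion (3 equiv carbenoid, no TMSCl, short time; zinc-carbenoid ring expansion of a cyclic β-keto ester) to give the ring-expanded keto ester F1. Its C2 ketone is ketalised (ethylene glycol, PPTS, benzene, reflux) to the bis-dioxolane F2. LDA in THF/DMPU at -78 °C followed by MeI alkylates the ester dienolate at C4 from the α-face to give the quaternary ester F3. BH3·THF, then NaOH/H2O2, gives the 5α-H, 6α-hydroxy ester F4, and LiAlH4 (THF, reflux) gives the diol F5. Aqueous 1 M HCl in THF removes both ketals to give the diketone diol F6. Me4NBH(OAc)3 in MeCN/AcOH at -20 °C should then reduce only the C2 ketone, by hydride delivery from the C19 alkoxyborohydride on the β-face (hydroxyl-directed triacetoxyborohydride reduction), to give 18.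

Step 10. Facial selectivity of the hydroboration may be poor: β-face addition, possibly delivered by the C19 alkoxyborane, would give the cis-fused 5β,6β-isomer. The fallback sets out from 15, returns at 18 and replaces kinetic facial control by thermodynamic control. The diol is silylated (TBSCl, imidazole, DMF) to the bis-TBS ether F7 and hydroborated as before to the C6 alcohol F8, taken on as a C5/C6 mixture. Dess–Martin oxidation, then K2CO3/MeOH to equilibrate C5, gives the trans-fused 6-ketone F9. Li/NH3/EtOH reduces it to the equatorial 6α-alcohol F10, and 1 M HCl in THF/MeOH removes the ketal and both silyl ethers to give 18.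

Step 16. The bromobutenolide may be ring-opened or hydrolysed by the aqueous base before coupling, or transmetalation of the hindered alkylborane may be slow. The fallback sets out from 23, returns at 26 and forms the same C12–C13 bond from an isolated electrophile-derived organozinc under base-free conditions. 9-BBN followed by NaOH/H2O2 gives the primary alcohol F11; I2, PPh3 and imidazole (Appel reaction) give the primary iodide F12; zinc dust with LiCl in THF gives the alkylzinc iodide F13; Negishi coupling of F13 with 24 (Pd(dba)2, SPhos, THF/DMA, rt) gives 26.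

**Further compounds**

F1 | step 8 | ethyl 9,9-(ethylenedioxy)-10β-methyl-2-oxo-Δ5-octalin-4-carboxylate (C4 epimers) | CCOC(=O)C1CC(=O)C[C@@]2(C)C1=CCCC23OCCO3
F2 | step 8 | 2,2:9,9-bis(ethylenedioxy) derivative of F1 | CCOC(=O)C1CC2(OCCO2)C[C@@]3(C)C1=CCCC34OCCO4
F3 | step 8 | ethyl 2,2:9,9-bis(ethylenedioxy)-4α,10β-dimethyl-Δ5-octalin-4β-carboxylate | CCOC(=O)[C@@]1(C)CC2(OCCO2)C[C@@]3(C)C1=CCCC34OCCO4
F4 | step 8 | ethyl 2,2:9,9-bis(ethylenedioxy)-6α-hydroxy-4α,10β-dimethyl-5α-decalin-4β-carboxylate | CCOC(=O)[C@@]1(C)CC2(OCCO2)C[C@@]3(C)[C@H]1[C@@H](O)CCC34OCCO4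
F5 | step 8 | 2,2:9,9-bis(ethylenedioxy)-4β-(hydroxymethyl)-4α,10β-dimethyl-5α-decalin-6α-ol | OC[C@@]1(C)CC2(OCCO2)C[C@@]3(C)[C@H]1[C@@H](O)CCC34OCCO4
F6 | step 8 | 6α-hydroxy-4β-(hydroxymethyl)-4α,10β-dimethyl-5α-decalin-2,9-dione | OC[C@@]1(C)CC(=O)C[C@@]2(C)[C@H]1[C@@H](O)CCC2=O
F7 | step 10 | 2,19-bis-O-TBS ether of 15 | CC(C)(C)[Si](C)(C)OC[C@@]1(C)C[C@H](O[Si](C)(C)C(C)(C)C)C[C@@]2(C)C1=CCCC23OCCO3
F8 | step 10 | 6-hydroxy hydroboration product of F7 (C5/C6 mixture) | CC(C)(C)[Si](C)(C)OC[C@@]1(C)C[C@H](O[Si](C)(C)C(C)(C)C)C[C@@]2(C)C1C(O)CCC23OCCO3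
F9 | step 10 | trans-fused (5α-H) 6-ketone, 2,19-bis-O-TBS, 9-dioxolane | CC(C)(C)[Si](C)(C)OC[C@@]1(C)C[C@H](O[Si](C)(C)C(C)(C)C)C[C@@]2(C)[C@H]1C(=O)CCC23OCCO3
F10 | step 10 | 6α-alcohol, 5α-H, 2,19-bis-O-TBS, 9-dioxolane | CC(C)(C)[Si](C)(C)OC[C@@]1(C)C[C@H](O[Si](C)(C)C(C)(C)C)C[C@@]2(C)[C@H]1[C@@H](O)CCC23OCCO3
F11 | step 16 | C12 primary alcohol from 23 (tris-TBS) | CC(C)(C)[Si](C)(C)OC[C@@]1(C)C[C@H](O[Si](C)(C)C(C)(C)C)C[C@@]2(C)[C@H]1[C@@H](O[Si](C)(C)C(C)(C)C)CC(C)=C2CCO
F12 | step 16 | C12 primary iodide (tris-TBS) | CC(C)(C)[Si](C)(C)OC[C@@]1(C)C[C@H](O[Si](C)(C)C(C)(C)C)C[C@@]2(C)[C@H]1[C@@H](O[Si](C)(C)C(C)(C)C)CC(C)=C2CCI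
F13 | step 16 | C12 alkylzinc iodide (tris-TBS) | CC(C)(C)[Si](C)(C)OC[C@@]1(C)C[C@H](O[Si](C)(C)C(C)(C)C)C[C@@]2(C)[C@H]1[C@@H](O[Si](C)(C)C(C)(C)C)CC(C)=C2CC[Zn]I
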